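## Structural features

The target is an eremophilane-type bicycle. Cyclohexane ring B (C1–C5, C10) shares the C5–C10 bond with ring A (C5–C10), a cross-conjugated cyclohexadienone (C6=C7–C8(=O)–C9=C10) that carries a 2-hydroperoxyprop-2-yl group (C11–C13) on C7. All four stereocentres lie in ring B and all four substituents sit on one face, called β here (the face of the C5 methyl): the quaternary C5 methyl, the adjacent C4 methyl, the C3 angelate next to C4, and the C1 hydroxyl, which is 1,3 to both C3 and C5. Because ring A is planar, the C5 methyl is axial on ring B, so both oxygen substituents are axial and syn to it. The fragile groups are the tertiary allylic hydroperoxide, the (Z)-configured angelate (isomerisation to the tiglate, acyl shift to the cis C1 hydroxyl under base) and the γ-hydroxy dienone. The real difficulty is the quaternary C5 next to C4, the two carbinols on the more hindered face, and the late introduction of the peroxide. The key step uses the fact that C5–C10, with a methyl at C5 and oxygen at C8, have the pattern of 2-methoxy-5-methylbenzoquinone, while C1–C4, with oxygen at C1 and C3 and a methyl at C4, are a 1,3-dioxygenated pentadiene; joining C4 to C5 and C1 to C10 closes ring B.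

## Logic of the disconnections

30 ⇒ 29. The O–C11 bond is cut and the C6=C7 double bond is moved back to C7=C11. A tertiary allylic hydroperoxide beside a conjugated alkene is the retron of a singlet-oxygen ene reaction, and cutting here keeps every earlier intermediate peroxide-free. The forward step must attack only the tetrasubstituted s-cis enone alkene of 29, bond at C11 and take hydrogen from C6.

29 ⇒ 28 ⇒ 27. The C1–H bond is cut (carbinol to ketone) and re-formed on the other face. The cycloaddition can place the C1 oxygen only on the α face, whereas 30 needs it on the hindered β face, which only hydride addition from the open α face provides. The forward reduction must take C1 and not C8, and 28 must not lose its C3 ester, which is β to the new ketone.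

27 ⇒ 26. The O–C(CH3)3 bond is cut. The ether is the form in which the C1 oxygen travels from the diene, inert to base, hydride and palladium. The acidolysis must spare the angelate and the dienone.

26 ⇒ 21 + 22. The C7=C11 bond is cut (aldol condensation retron), so three carbons leave as a trivial ketone. The enolate of 21 must form at C7 only and the dehydration must give the conjugated alkene.

21 ⇒ 20. The C6–H and C7–H bonds are cut, which restores C6=C7. The carbonyl transposition that creates the C8 ketone necessarily leaves this double bond, whereas the aldol needs a C7 methylene. The hydrogenation must touch the disubstituted bond only.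

20 ⇒ 17 + 18. The ester C–O bond is cut. 17 has a single hydroxyl, and the ester is brought in only after the last aluminium hydride step. The acylation must work on an axial, hindered carbinol and keep the (Z)-alkene.

17 ⇒ 14. The C3–H bond is cut (carbinol to ketone) and the enone C6=C7–C8=O is traced to the vinylogous ester C6(=O)–C7=C8–OMe. Hydride from the α face sets C3, and the vinylogous ester is what the quinone supplies. The forward step needs a bulky hydride for C3, 1,2-reduction at the hindered C6, and acid mild enough for the tert-butyl ether.

14 ⇒ 13 ⇒ 12 ⇒ 10. The C3 ketone is masked as a silyl enol ether and the C9–H bond is cut back to C9–O (triflate, then ketone). The quinone carbonyl C9 must end as the C9=C10 alkene, and enolisation towards C10 with C3 masked fixes its position. Sulfonylation of the enolate must outrun loss of the C1 alkoxide.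

10 ⇒ 9 ⇒ 7. The silyl group is exchanged and the C4–H bond is cut (epimer). The endo adduct has the C4 methyl α; only while C10 is still sp3 and the fusion cis does the 4β epimer win clearly, so the correction comes directly after the cycloaddition. The equilibration must not eliminate the C1 ether.

7 ⇒ 5 + 6. C4–C5 and C1–C10 are cut ([4+2]). Two achiral partners give all ten ring carbons, three oxygens, both methyls and the quaternary centre. The forward step must be site-, regio-, endo- and face-selective.

5 ⇒ 4 ⇒ 3 ⇒ 1 + 2. The O–Si bond, the vinylic C–O bond and the acyl–vinyl C–C bond are cut. 4 is the stable precursor of the diene, its alkoxy group comes by addition–elimination on 3, and 3 by acylation of 2 with 1. The forward steps must give (E) at C1=C2 and (Z) at C3=C4.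

## Other disconnections considered

Alternative 1: The cut is at C5–C10 and C6=C7, back to the open-chain keto aldehyde A1. Forward, an amine catalyst would form the enamine of the α-branched aldehyde, C5 would add to C10 of the enone (6-exo-trig closure of ring B), and the 1,5-keto aldehyde would close ring A by aldol condensation to give A2.
- In favour: C1, C3 and C4 are built in the chain with the target configuration and with two different silyl ethers. Neither the C4 epimerisation (step 5) nor the C1 inversion (steps 15–17) would be needed, and O3 could be freed selectively for the angelate. On this point the alternative is better than the chosen plan.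
- Against: the enamine has to come from an α,α-disubstituted aldehyde and create a quaternary centre beside a tertiary one. The face selectivity at C5 would rest on the resident centres or on a chiral amine that may oppose them. A1 needs a long sequence of acyclic stereocontrol.
- Comparison: A2 still lacks C9=C10 and the C7 side chain, so the endgame is no shorter than from 17. The chosen plan makes the bicycle in one concerted step from two small achiral pieces but pays with two centres to correct; the alternative is a stepwise polar cascade that shifts the effort into the precursor, and its linear sequence would probably be longer. Both plans are equal in needing the same late ene reaction.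

Alternative 2: The cut is at C5–C6 and C7–C8, giving the ring B dienol silyl ether A3 and methyl vinyl ketone A4. Forward, their cycloaddition on heating or under pressure would give A5.
- In favour: C9=C10 is in place, the C8 oxygen is on the right carbon without a carbonyl transposition, and the acetyl group brings C11 and one methyl. Ring A would need fewer redox steps than in the chosen route, which is a point where the alternative is better. The dienophile should bond to C5 anti to the neighbouring C4 methyl, which is the required sense.
- Against: the diene terminus C5 is fully substituted and the quaternary centre is made intermolecularly with a modest dienophile. This calls for forcing conditions, under which polymerisation of A4 and loss of the silyl dienol ether compete. All three ring B stereocentres must come from a separate enantioselective synthesis of A3.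
- Comparison: both plans are [4+2] reactions, but the chosen one uses a strongly activated quinone under catalyst control of absolute configuration, whereas here control is by substrate. The steps saved after A5 are likely to be spent on A3.

Alternative 3: The cut is at C5–C10 and C8–C9, back to the acyclic trienone A6. Forward, an intramolecular Diels–Alder reaction would close both rings to give A7.
- In favour: both rings and the quaternary centre form in one step, and intramolecularity helps the hindered diene terminus. The chain should be accessible by aldol chemistry. C1 arrives as a ketone, so the 1β-alcohol would need only a reduction from the α face and no inversion; on this point the alternative is equal to or better than the chosen plan.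
- Against: A7 has no oxygen at C8, no C9=C10 and no C7 side chain. C8 would need allylic oxidation, then desaturation towards C10 beside the C1 carbonyl, then C7 functionalisation. The methyl on the diene terminus of A6 points inside in the reactive conformation, which should slow the cycloaddition and make ring-fusion and face control by the C3/C4 centres uncertain. The vinyl ketone is prone to polymerise.
- Comparison: the bicycle might be reached in slightly fewer steps than in the chosen route, but the post-cyclisation oxidation work is heavier and the absolute configuration again has to be built into the chain.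

Key step: step 4

The BINOL–TiCl2(OiPr)2 complex is taken as whichever enantiomer leaves open the quinone face that leads to 7 as drawn; the sense of induction is to be established on the first run.

## Steps

Step 1
Reactants: 1 propanoyl chloride; 2 acetylene
Product: 3 (E)-1-chloropent-1-en-3-one
Conditions: AlCl3, CH2Cl2, 0 °C → rt, acetylene stream
Reagents that add atoms: none
Why: Friedel–Crafts-type acylation of acetylene: the acylium ion from 1 adds to the alkyne and chloride captures the vinyl cation; the stable (E)-β-chlorovinyl ketone is isolated by distillation.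

Step 2
Reactants: 3 (E)-1-chloropent-1-en-3-one
Product: 4 (E)-1-tert-butoxypent-1-en-3-one
Conditions: KOtBu, tBuOH/THF, 0 °C
Reagents that add atoms: potassium tert-butoxide, CC(C)(C)[O-].[K+]
Why: Addition–elimination (vinylogous acyl substitution): tert-butoxide adds to the β-carbon and chloride leaves; the conjugated (E)-β-alkoxy enone is the thermodynamic product.

Step 3
Reactants: 4 (E)-1-tert-butoxypent-1-en-3-one
Product: 5 (1E,3Z)-1-tert-butoxy-3-(trimethylsilyloxy)penta-1,3-diene
Conditions: Me3SiOTf, Et3N, Et2O, 0 °C
Reagents that add atoms: trimethylsilyl trifluoromethanesulfonate, C[Si](C)(C)OS(=O)(=O)C(F)(F)F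
Why: Soft enolisation and O-silylation of the ethyl ketone; amine/silyl triflate conditions give the (Z)-silyl enol ether, so both terminal substituents of the diene point outside.

Step 4
Reactants: 5 (1E,3Z)-1-tert-butoxy-3-(trimethylsilyloxy)penta-1,3-diene; 6 2-methoxy-5-methyl-1,4-benzoquinone
Product: 7 cis-fused endo adduct 1α-tert-butoxy-8-methoxy-4α,5β-dimethyl-3-(trimethylsilyloxy)-10β-H-octalin-2,7-diene-6,9-dione (target numbering)
Conditions: BINOL/TiCl2(OiPr)2 (1:1, 10 mol%; BINOL enantiomer chosen for the required quinone face), CH2Cl2–toluene, −40 °C; filtration through Et3N-deactivated silica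
Reagents that add atoms: none
Why: Lewis-acid-catalysed Diels–Alder reaction of normal electron demand, concerted but asynchronous, the closest known type being the BINOL–titanium-catalysed enantioselective cycloaddition of 1-alkoxy-3-silyloxy dienes to quinones. Ring B is closed by the intermolecular [4+2] addition itself, C4–C5 and C1–C10 forming suprafacially on both partners in one step. Site selectivity: the C7=C8 bond of 6 is a vinylogous ester deactivated by the methoxy group, so only the methyl-bearing C5=C10 bond reacts. Regioselectivity: titanium chelates the C9 carbonyl and the C8 methoxy oxygen, which makes C5 (β to C9) the electrophilic terminus; it meets C4 of the diene, the terminus with the largest HOMO coefficient under the push of both oxygens, and this creates the quaternary centre. C5: its configuration follows from the quinone face left open by the binaphtholate ligand. C10: suprafacial addition to the quinone makes the ring fusion cis. C1 and C4: the endo approach (quinone ring under the diene) together with the (1E,3Z) geometry places the tert-butoxy group and the C4 methyl on the α face, trans to the angular methyl, and both are corrected later (step 5 and steps 15–17). The mild work-up keeps the silyl enol ether for characterisation of the adduct.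

Step 5
Reactants: 7 cis-fused endo adduct
Product: 9 1α-tert-butoxy-8-methoxy-4β,5β-dimethyl-10β-H-Δ7-octalin-3,6,9-trione, via 4α-methyl triketone 8 (not isolated)
Conditions: K2CO3 (0.2 equiv), MeOH, 0 °C → rt
Reagents that add atoms: none
Why: Methanolysis of the silyl enol ether gives 8, and thermodynamic epimerisation through the C3–C4 enolate then inverts C4: in the cis-fused bicycle only the 4β epimer can hold the C4 methyl and the C1 tert-butoxy group both equatorial (in the 4α epimer the methyl is syn-axial to C9 or the ether syn-axial to C6). The equatorial tert-butoxide is poorly aligned for E1cB loss, and any epimerisation at C10 is harmless because C10 becomes sp2 in step 7.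

Step 6
Reactants: 9 1α-tert-butoxy-8-methoxy-4β,5β-dimethyl-10β-H-Δ7-octalin-3,6,9-trione
Product: 10 1α-tert-butoxy-3-(tert-butyldimethylsilyloxy)-8-methoxy-4β,5β-dimethyl-10β-H-octalin-2,7-diene-6,9-dione
Conditions: tBuMe2SiOTf, Et3N, CH2Cl2, −78 °C
Reagents that add atoms: tert-butyldimethylsilyl trifluoromethanesulfonate, CC(C)(C)[Si](C)(C)OS(=O)(=O)C(F)(F)F
Why: Kinetic soft enolisation and O-silylation take the unhindered C2 methylene and leave the hindered C10–H and the C4 centre untouched; masking C3 makes C10–H the only acidic hydrogen for step 7.

Step 7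
Reactants: 10 1α-tert-butoxy-3-(tert-butyldimethylsilyloxy)-8-methoxy-4β,5β-dimethyl-10β-H-octalin-2,7-diene-6,9-dione
Product: 12 1α-tert-butoxy-3-(tert-butyldimethylsilyloxy)-8-methoxy-4β,5β-dimethyl-6-oxo-octalin-2,7,9-trien-9-yl trifluoromethanesulfonate, via potassium enolate 11 (not isolated)
Conditions: KN(SiMe3)2, THF, −78 °C; then PhNTf2, −78 °C
Reagents that add atoms: N-phenylbis(trifluoromethanesulfonimide), O=S(=O)(N(c1ccccc1)S(=O)(=O)C(F)(F)F)C(F)(F)F
Why: Enol triflate formation: C10–H is the only enolisable hydrogen, and O-sulfonylation of the enolate at −78 °C is faster than loss of the poor leaving group tert-butoxide; this fixes the C9=C10 double bond.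

Step 8
Reactants: 12 enol triflate
Product: 13 1α-tert-butoxy-3-(tert-butyldimethylsilyloxy)-8-methoxy-4β,5β-dimethyl-octalin-2,7,9-trien-6-one
Conditions: Pd(OAc)2 (5 mol%), PPh3, Bu3N, HCO2H, DMF, 60 °C
Reagents that add atoms: none
Why: Palladium-catalysed formate reduction of an enol triflate (oxidative addition to zerovalent palladium, formate-to-hydride exchange with loss of CO2, reductive elimination); the amine-buffered medium leaves the silyl enol ether and the tert-butyl ether intact.

Step 9
Reactants: 13 1α-tert-butoxy-3-(tert-butyldimethylsilyloxy)-8-methoxy-4β,5β-dimethyl-octalin-2,7,9-trien-6-one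
Product: 14 1α-tert-butoxy-8-methoxy-4β,5β-dimethyl-octalin-7,9-diene-3,6-dione
Conditions: Bu4NF, AcOH, THF, 0 °C
Reagents that add atoms: none
Why: Fluoride-induced cleavage of the silyl enol ether with immediate protonation at C2 by acetic acid; the buffered medium avoids both β-elimination of tert-butanol and enolisation towards C4.

Step 10
Reactants: 14 1α-tert-butoxy-8-methoxy-4β,5β-dimethyl-octalin-7,9-diene-3,6-dione
Product: 17 1α-tert-butoxy-3β-hydroxy-4β,5β-dimethyl-octalin-6,9-dien-8-one, via 3β-hydroxy enone 15 (not isolated), via 3β,6-diol 16 (not isolated)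
Conditions: LiBH(sBu)3, THF, −78 °C; then iBu2AlH, −78 → 0 °C; then 1 M HCl, THF, 0 °C → rt
Reagents that add atoms: water, O
Why: Two hydride reductions followed by a Stork–Danheiser transposition: the bulky borohydride attacks the C3 ketone equatorially from the α face, opposite the axial C5 methyl, and gives the axial 3β-alcohol, while the neopentylic, vinylogous-ester carbonyl C6 waits for iBu2AlH. Aqueous acid then ionises the C6 carbinol with help from the C8 methoxy group and hydrolysis gives the C6=C7–C8(=O)–C9=C10 dienone.

Step 11
Reactants: 17 1α-tert-butoxy-3β-hydroxy-4β,5β-dimethyl-octalin-6,9-dien-8-one; 18 angelic acid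
Product: 20 3β-angeloyloxy-1α-tert-butoxy-4β,5β-dimethyl-octalin-6,9-dien-8-one, via mixed anhydride 19 (not isolated)
Conditions: 2,4,6-Cl3C6H2COCl, Et3N, toluene, rt; then 17, 80 °C
Reagents that add atoms: none
Why: Yamaguchi esterification through the mixed anhydride; working without a nucleophilic amine catalyst is the usual way to keep the (Z)-geometry of the angelate, and the C3 hydroxyl is the only one in 17.

Step 12
Reactants: 20 3β-angeloyloxy-1α-tert-butoxy-4β,5β-dimethyl-octalin-6,9-dien-8-one
Product: 21 3β-angeloyloxy-1α-tert-butoxy-4β,5β-dimethyl-Δ9-octalin-8-one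
Conditions: H2 (1 atm), RhCl(PPh3)3 (10 mol%), toluene–EtOH, rt
Reagents that add atoms: none
Why: Homogeneous hydrogenation with RhCl(PPh3)3 reduces the cis-disubstituted C6=C7 bond of a cross-conjugated dienone and leaves the trisubstituted C9=C10 bond and the trisubstituted angelate alone, as in the selective 1,2-reduction of steroidal 1,4-dien-3-ones.

Step 13
Reactants: 21 3β-angeloyloxy-1α-tert-butoxy-4β,5β-dimethyl-Δ9-octalin-8-one; 22 acetone
Product: 24 3β-angeloyloxy-1α-tert-butoxy-7-(2-hydroxypropan-2-yl)-4β,5β-dimethyl-Δ9-octalin-8-one (C7 epimers), via lithium enolate 23 (not isolated)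
Conditions: LiN(iPr)2, THF, −78 °C; ZnCl2; then acetone, −78 → −40 °C
Reagents that add atoms: none
Why: Directed aldol addition: kinetic deprotonation of the enone at the α′ carbon C7 (not at the γ carbon C1) and addition to acetone; the ketone is far more acidic than the angelate, which has no α-hydrogen, and the new C7 centre disappears in step 14.

Step 14
Reactants: 24 aldol adduct
Product: 26 3β-angeloyloxy-1α-tert-butoxy-4β,5β-dimethyl-eremophila-7(11),9-dien-8-one, via tertiary mesylate 25 (not isolated)
Conditions: MeSO2Cl, Et3N, CH2Cl2, 0 °C; then DBU, rt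
Reagents that add atoms: none
Why: Dehydration by E1cB elimination of the tertiary mesylate through the C7 enolate completes the aldol condensation and gives the conjugated tetrasubstituted C7=C11 alkene; any isopropenyl isomer is brought into conjugation by the amidine base.

Step 15
Reactants: 26 3β-angeloyloxy-1α-tert-butoxy-4β,5β-dimethyl-eremophila-7(11),9-dien-8-one
Product: 27 3β-angeloyloxy-1α-hydroxy-4β,5β-dimethyl-eremophila-7(11),9-dien-8-one
Conditions: CF3CO2H/CH2Cl2 (1:4), 0 °C
Reagents that add atoms: none
Why: Acidolysis of the tert-butyl ether with loss of isobutene through the tert-butyl cation; the C1–O bond itself does not ionise because the cation would be γ to the dienone carbonyl, and angelates tolerate cold trifluoroacetic acid.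

Step 16
Reactants: 27 3β-angeloyloxy-1α-hydroxy-4β,5β-dimethyl-eremophila-7(11),9-dien-8-one
Product: 28 3β-angeloyloxy-4β,5β-dimethyl-eremophila-7(11),9-diene-1,8-dione
Conditions: Dess–Martin periodinane, CH2Cl2, 0 °C → rt
Reagents that add atoms: none
Why: Dess–Martin oxidation of the allylic alcohol under non-basic conditions, chosen because the product is a β-acyloxy ketone that would lose angelic acid with base; 28 is used at once.

Step 17
Reactants: 28 3β-angeloyloxy-4β,5β-dimethyl-eremophila-7(11),9-diene-1,8-dione
Product: 29 3β-angeloyloxy-1β-hydroxy-4β,5β-dimethyl-eremophila-7(11),9-dien-8-one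
Conditions: NaBH4, CeCl3·7H2O, MeOH, −78 °C
Reagents that add atoms: none
Why: Luche reduction: 1,2-hydride addition to the C1 carbonyl, which is more electrophilic and less hindered than the doubly conjugated C8 carbonyl beside the isopropylidene group. Hydride enters from the α face because the β face is blocked by the axial C5 methyl and the axial C3 angelate, which gives the 1β-alcohol.

Step 18
Reactants: 29 3β-angeloyloxy-1β-hydroxy-4β,5β-dimethyl-eremophila-7(11),9-dien-8-one
Product: 30 3β-angeloyloxy-11-hydroperoxy-1β-hydroxy-4β,5β-dimethyl-eremophila-6,9-dien-8-one (CNP0300636.1)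
Conditions: O2, hν (visible), tetraphenylporphyrin (cat.), CH2Cl2, 0 °C
Reagents that add atoms: dioxygen, O=O
Why: Schenck ene reaction of singlet oxygen with the s-cis enone: oxygen bonds to the β-carbon C11 and hydrogen is taken from C6, the position geminal to the carbonyl, so the C6=C7 bond and the tertiary hydroperoxide appear together. The electron-poor angelate and the s-trans C9=C10 enone react much more slowly, and no stereocentre is touched.

## Compound list

1 | propanoyl chloride | CCC(Cl)=O | starting material
2 | acetylene | C#C | starting material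
3 | (E)-1-chloropent-1-en-3-one | CCC(=O)/C=C/Cl | intermediate
4 | (E)-1-tert-butoxypent-1-en-3-one | CCC(=O)/C=C/OC(C)(C)C | intermediate
5 | (1E,3Z)-1-tert-butoxy-3-(trimethylsilyloxy)penta-1,3-diene | CC(C)(C)O/C=C/C(O[Si](C)(C)C)=C/C | intermediate
6 | 2-methoxy-5-methyl-1,4-benzoquinone | COC1=CC(=O)C(C)=CC1=O | starting material
7 | cis-fused endo adduct, 1α-tert-butoxy-8-methoxy-4α,5β-dimethyl-3-(trimethylsilyloxy)-10β-H-octalin-2,7-diene-6,9-dione | CC(C)(C)O[C@H]1C=C(O[Si](C)(C)C)[C@@H](C)[C@@]2(C)C(=O)C=C(OC)C(=O)[C@@H]12 | intermediate
8 | 4α-methyl triketone, 1α-tert-butoxy-8-methoxy-4α,5β-dimethyl-10β-H-Δ7-octalin-3,6,9-trione | CC(C)(C)O[C@H]1CC(=O)[C@@H](C)[C@@]2(C)C(=O)C=C(OC)C(=O)[C@@H]12 | intermediate (not isolated)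
9 | 1α-tert-butoxy-8-methoxy-4β,5β-dimethyl-10β-H-Δ7-octalin-3,6,9-trione | CC(C)(C)O[C@H]1CC(=O)[C@H](C)[C@@]2(C)C(=O)C=C(OC)C(=O)[C@@H]12 | intermediate
10 | 1α-tert-butoxy-3-(tert-butyldimethylsilyloxy)-8-methoxy-4β,5β-dimethyl-10β-H-octalin-2,7-diene-6,9-dione | CC(C)(C)O[C@H]1C=C(O[Si](C)(C)C(C)(C)C)[C@H](C)[C@@]2(C)C(=O)C=C(OC)C(=O)[C@@H]12 | intermediate
11 | potassium enolate of 10 (C9–O, C9=C10) | CC(C)(C)O[C@H]1C=C(O[Si](C)(C)C(C)(C)C)[C@H](C)[C@@]2(C)C(=O)C=C(OC)C([O-])=C12.[K+] | intermediate (not isolated)
12 | 1α-tert-butoxy-3-(tert-butyldimethylsilyloxy)-8-methoxy-4β,5β-dimethyl-6-oxo-octalin-2,7,9-trien-9-yl trifluoromethanesulfonate | CC(C)(C)O[C@H]1C=C(O[Si](C)(C)C(C)(C)C)[C@H](C)[C@@]2(C)C(=O)C=C(OC)C(OS(=O)(=O)C(F)(F)F)=C12 | intermediate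
13 | 1α-tert-butoxy-3-(tert-butyldimethylsilyloxy)-8-methoxy-4β,5β-dimethyl-octalin-2,7,9-trien-6-one | CC(C)(C)O[C@H]1C=C(O[Si](C)(C)C(C)(C)C)[C@H](C)[C@@]2(C)C(=O)C=C(OC)C=C12 | intermediate
14 | 1α-tert-butoxy-8-methoxy-4β,5β-dimethyl-octalin-7,9-diene-3,6-dione | CC(C)(C)O[C@H]1CC(=O)[C@H](C)[C@@]2(C)C(=O)C=C(OC)C=C12 | intermediate
15 | 3β-hydroxy enone, 1α-tert-butoxy-3β-hydroxy-8-methoxy-4β,5β-dimethyl-octalin-7,9-dien-6-one (formed as its lithium alkoxide) | CC(C)(C)O[C@H]1C[C@H](O)[C@H](C)[C@@]2(C)C(=O)C=C(OC)C=C12 | intermediate (not isolated)
16 | 3β,6-diol, 1α-tert-butoxy-8-methoxy-4β,5β-dimethyl-octalin-7,9-diene-3β,6-diol (C6 epimers, formed as its aluminium alkoxide) | CC(C)(C)O[C@H]1C[C@H](O)[C@H](C)[C@@]2(C)C(O)C=C(OC)C=C12 | intermediate (not isolated)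
17 | 1α-tert-butoxy-3β-hydroxy-4β,5β-dimethyl-octalin-6,9-dien-8-one | CC(C)(C)O[C@H]1C[C@H](O)[C@H](C)[C@@]2(C)C=CC(=O)C=C12 | intermediate
18 | angelic acid, (Z)-2-methylbut-2-enoic acid | C/C=C(/C)C(=O)O | starting material
19 | mixed anhydride, angelic 2,4,6-trichlorobenzoic anhydride | C/C=C(/C)C(=O)OC(=O)c1c(Cl)cc(Cl)cc1Cl | intermediate (not isolated)
20 | 3β-angeloyloxy-1α-tert-butoxy-4β,5β-dimethyl-octalin-6,9-dien-8-one | CC(C)(C)O[C@H]1C[C@H](OC(=O)/C(C)=C\C)[C@H](C)[C@@]2(C)C=CC(=O)C=C12 | intermediate
21 | 3β-angeloyloxy-1α-tert-butoxy-4β,5β-dimethyl-Δ9-octalin-8-one | CC(C)(C)O[C@H]1C[C@H](OC(=O)/C(C)=C\C)[C@H](C)[C@@]2(C)CCC(=O)C=C12 | intermediate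
22 | acetone | CC(C)=O | starting material
23 | lithium enolate of 21 (C8–O, C7=C8) | CC(C)(C)O[C@H]1C[C@H](OC(=O)/C(C)=C\C)[C@H](C)[C@@]2(C)CC=C([O-])C=C12.[Li+] | intermediate (not isolated)
24 | 3β-angeloyloxy-1α-tert-butoxy-7-(2-hydroxypropan-2-yl)-4β,5β-dimethyl-Δ9-octalin-8-one (C7 epimers) | CC(C)(C)O[C@H]1C[C@H](OC(=O)/C(C)=C\C)[C@H](C)[C@@]2(C)CC(C(C)(C)O)C(=O)C=C12 | intermediate
25 | tertiary mesylate of 24 | CC(C)(C)O[C@H]1C[C@H](OC(=O)/C(C)=C\C)[C@H](C)[C@@]2(C)CC(C(C)(C)OS(C)(=O)=O)C(=O)C=C12 | intermediate (not isolated)
26 | 3β-angeloyloxy-1α-tert-butoxy-4β,5β-dimethyl-eremophila-7(11),9-dien-8-one | CC(C)(C)O[C@H]1C[C@H](OC(=O)/C(C)=C\C)[C@H](C)[C@@]2(C)CC(=C(C)C)C(=O)C=C12 | intermediate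
27 | 3β-angeloyloxy-1α-hydroxy-4β,5β-dimethyl-eremophila-7(11),9-dien-8-one | O[C@H]1C[C@H](OC(=O)/C(C)=C\C)[C@H](C)[C@@]2(C)CC(=C(C)C)C(=O)C=C12 | intermediate
28 | 3β-angeloyloxy-4β,5β-dimethyl-eremophila-7(11),9-diene-1,8-dione | O=C1C[C@H](OC(=O)/C(C)=C\C)[C@H](C)[C@@]2(C)CC(=C(C)C)C(=O)C=C12 | intermediate
29 | 3β-angeloyloxy-1β-hydroxy-4β,5β-dimethyl-eremophila-7(11),9-dien-8-one | O[C@@H]1C[C@H](OC(=O)/C(C)=C\C)[C@H](C)[C@@]2(C)CC(=C(C)C)C(=O)C=C12 | intermediate
30 | CNP0300636.1, 3β-angeloyloxy-11-hydroperoxy-1β-hydroxy-4β,5β-dimethyl-eremophila-6,9-dien-8-one | C/C=C(/C)C(=O)O[C@H]1C[C@@H](O)C2=CC(=O)C(C(C)(C)OO)=C[C@]2(C)[C@H]1C | target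

## Step count and least certain steps

Total: 18 steps. Longest linear sequence: 18 steps (1 → 30); 6, 18 and 22 are purchased.

Step 4 (key step). The chiral titanium complex may discriminate poorly between the faces of this quinone, or it may strip the trimethylsilyl group from 5 before cycloaddition, so that the diene is lost in Michael-type side reactions. Fallback: 5 and 6 are combined without catalyst (toluene, 40 °C), where site, regio and endo selectivity are substrate-controlled; this gives 7 together with its mirror image, the enantiomeric adduct F1. Step 5 is run on the racemate to give 9 and the enantiomeric triketone F2, and 9 is separated by preparative chromatography on a chiral stationary phase (amylose tris(3,5-dimethylphenylcarbamate)). The fallback sets out from 5 and 6 and rejoins the route at 9.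

Step 5. β-Elimination of tert-butanol through the C3 or C9 enolate may compete with epimerisation, and the C4 ratio may fall if the ring fusion drifts to trans, where the preference for the 4β epimer is smaller.

Step 7. The enolate may expel tert-butoxide before it is sulfonylated, because allylic strain pushes the C1–O bond into alignment with the enolate π system, and O-sulfonylation next to the C8 methoxy group may be slow. Fallback: the C9 ketone of 10 is reduced with NaBH4/CeCl3·7H2O (the vinylogous-ester carbonyl C6 is inert) to the C9 carbinol F3. It is dehydrated towards C10, the only β-hydrogen, with the Burgess reagent (syn elimination) or Martin sulfurane (anti elimination), whichever fits the configuration found at C9, to give 13. The fallback sets out from 10 and rejoins at 13.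

Step 11. Acylation of the hindered axial alcohol may be slow, and prolonged heating may isomerise the angelate to the tiglate. Fallback: 17 is coupled with 2-[bis(2,2,2-trifluoroethoxy)phosphoryl]propanoic acid (DCC, DMAP) to the phosphonate ester F4. A Still–Gennari olefination with acetaldehyde (KN(SiMe3)2, 18-crown-6, THF, −78 °C) then builds the (Z)-alkene on the molecule and gives 20. The fallback sets out from 17 and rejoins at 20.

Step 17. Hydride may also attack C8 or add in conjugate fashion to the ene-dione, and the β-acyloxy ketone may lose angelic acid in the basic medium. Fallback: both carbonyl groups of 28 are reduced on purpose (excess NaBH4/CeCl3·7H2O, −40 °C) to the 1β,8-diol F5. Only the doubly allylic, unhindered C8 carbinol is then re-oxidised with MnO2 (CH2Cl2, rt); the axial C1 carbinol between the C5 methyl and the C3 ester should react far more slowly. The fallback sets out from 28 and rejoins at 29.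

## Further compounds

F1 | step 4 | enantiomeric adduct (mirror image of 7) | CC(C)(C)O[C@@H]1C=C(O[Si](C)(C)C)[C@H](C)[C@]2(C)C(=O)C=C(OC)C(=O)[C@H]12
F2 | step 4 | enantiomeric triketone (mirror image of 9) | CC(C)(C)O[C@@H]1CC(=O)[C@@H](C)[C@]2(C)C(=O)C=C(OC)C(=O)[C@H]12
F3 | step 7 | C9 carbinol, 1α-tert-butoxy-3-(tert-butyldimethylsilyloxy)-9-hydroxy-8-methoxy-4β,5β-dimethyl-10β-H-octalin-2,7-dien-6-one (C9 configuration open) | CC(C)(C)O[C@H]1C=C(O[Si](C)(C)C(C)(C)C)[C@H](C)[C@@]2(C)C(=O)C=C(OC)C(O)[C@@H]12
F4 | step 11 | phosphonate ester, 3β-{2-[bis(2,2,2-trifluoroethoxy)phosphoryl]propanoyloxy}-1α-tert-butoxy-4β,5β-dimethyl-octalin-6,9-dien-8-one | CC(C)(C)O[C@H]1C[C@H](OC(=O)C(C)P(=O)(OCC(F)(F)F)OCC(F)(F)F)[C@H](C)[C@@]2(C)C=CC(=O)C=C12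
F5 | step 17 | 1β,8-diol, 3β-angeloyloxy-4β,5β-dimethyl-eremophila-7(11),9-diene-1β,8-diol (C8 configuration open) | O[C@@H]1C[C@H](OC(=O)/C(C)=C\C)[C@H](C)[C@@]2(C)CC(=C(C)C)C(O)C=C12
A1 | alternative 1 | keto aldehyde, (E)-6-(tert-butyldimethylsilyloxy)-2,3-dimethyl-9-oxo-4-(triethylsilyloxy)dec-7-enal (C2 of the chain open) | CC(=O)/C=C/[C@H](O[Si](C)(C)C(C)(C)C)C[C@H](O[Si](CC)(CC)CC)[C@H](C)C(C)C=O
A2 | alternative 1 | cis-fused 1-(tert-butyldimethylsilyloxy)-4,5-dimethyl-3-(triethylsilyloxy)-Δ6-octalin-8-one | CC[Si](CC)(CC)O[C@H]1C[C@@H](O[Si](C)(C)C(C)(C)C)[C@@H]2CC(=O)C=C[C@]2(C)[C@H]1C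
A3 | alternative 2 | ring B dienol silyl ether, 1-[(E)-2-(triethylsilyloxy)vinyl]cyclohexene with 2,3-dimethyl, 4-(4-methoxybenzyloxy) and 6-(tert-butyldimethylsilyloxy) groups | COc1ccc(CO[C@H]2C[C@@H](O[Si](C)(C)C(C)(C)C)C(/C=C/O[Si](CC)(CC)CC)=C(C)[C@H]2C)cc1
A4 | alternative 2 | methyl vinyl ketone | C=CC(C)=O
A5 | alternative 2 | endo adduct, 7-acetyl-8-(triethylsilyloxy)-eremophil-9-ene core with the C1 silyl ether and the C3 4-methoxybenzyl ether | COc1ccc(CO[C@H]2C[C@@H](O[Si](C)(C)C(C)(C)C)C3=C[C@H](O[Si](CC)(CC)CC)[C@H](C(C)=O)C[C@]3(C)[C@H]2C)cc1
A6 | alternative 3 | trienone, (7E)-5-(tert-butyldimethylsilyloxy)-6,7-dimethyldeca-1,7,9-trien-3-one | C=C/C=C(\C)[C@@H](C)[C@@H](O[Si](C)(C)C(C)(C)C)CC(=O)C=C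
A7 | alternative 3 | cis-fused 3-(tert-butyldimethylsilyloxy)-4,5-dimethyl-Δ6-octalin-1-one | CC(C)(C)[Si](C)(C)O[C@H]1CC(=O)[C@@H]2CCC=C[C@]2(C)[C@H]1C
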